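A plain equilibrium J + L ⇌ G fails on two runs. With [L] taken as charge less J used, [G]/([J][L]) at 5.00 d reads 0.820 M⁻¹ on Monday's run and 0.426 M⁻¹ on Wednesday's.

These are the minutes of a short meeting on the flask below.

| flask | J | L | remark | time |
|---|---|---|---|---|
| Monday's | 0.50 M | 0.32 M | run made earlier |  |
| Wednesday's | 0.50 M | 0.71 M | run made earlier |  |
| Friday's | 0.25 M | 0.475 M | run made earlier |  |
| flask | 0.50 M | 0.475 M |  | 6.0 d |

| run | time / d | J / % | G / % |
|---|---|---|---|
| Monday's | 0.417 | 89.5 | 10.4 |
| Monday's | 1.25 | 85.3 | 14.2 |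
| Monday's | 2.00 | 83.9 | 14.7 |
| Monday's | 3.00 | 83.5 | 15.9 |
| Monday's | 5.00 | 83.0 | 16.0 |
| Wednesday's | 0.417 | 84.2 | 15.3 |
| Wednesday's | 1.25 | 80.1 | 18.8 |
| Wednesday's | 2.00 | 79.4 | 19.3 |
| Wednesday's | 3.00 | 79.4 | 20.2 |
| Wednesday's | 5.00 | 78.4 | 20.1 |
| Friday's | 0.417 | 86.4 | 12.9 |
| Friday's | 0.833 | 82.5 | 16.4 |
| Friday's | 1.25 | 80.6 | 18.6 |
| Friday's | 2.50 | 78.3 | 20.1 |
| Friday's | 5.00 | 77.4 | 21.6 |

(standard deviation of a reading: 0.3 percentage points)

- how much J there is at 6.0 d, in percent of the J charged
- how much G there is at 6.0 d, in percent of the J charged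
- how much E there is at 6.0 d, in percent of the J charged
- how much Q there is at 6.0 d, in percent of the J charged

- what was read earlier has a scatter of 0.3 percentage points, one standard deviation

Ana, in the chair, accepted those two readings and asked what else might stop J. Ben proposed that L destroys itself, at second order in [L]. J would then fall as a pseudo-first-order loss, at a rate proportional to [L].

Holding [J] steady, Ben integrated [L] over time in closed form. The reach, ln([J] charged/[J] left), comes to (1/r) ln(1 + r[L]/[J]), with [L] and [J] as charged. Here r is the rate constant of L's loss with itself over that of J + L.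

Cara objected that r is unknown. Ben answered that where r[L]/[J] is large the 1 drops out, so two runs at equal [J] charged give the slope directly. From Monday's and Wednesday's last readings it reads 0.0715. This is the reach slope, the rise of the reach per unit of ln[L] charged, at fixed [J] charged.

Cara tested it on Friday's run, where the ratio [L]/[J] carries the change. It gave J 76.8% against the reading 77.4%.

My own reckoning for the flask, taken as on its plateau at 6.0 d, gives J 80.7%. The two runs leave a mean of 1.2 percentage points unread, for E and Q together, so G is 18.1%.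

The forecast gave J 80.7%, G 18.1%, E 1.1% and Q 0.1%, adding: “The mechanism is uncertain, so this is an estimate.”

The flask gives J 80.9%, G 18.1%, E 0.871% and Q 0.126%.

    J + L → G + X (k = 2.78 × 10⁻⁵ M⁻¹ s⁻¹)
    L + G → E + X (k = 1.37 × 10⁻⁵ M⁻¹ s⁻¹)
    L + E → Q + X (k = 5.40 × 10⁻⁵ M⁻¹ s⁻¹)
    L + Q ⇌ D + X (K = 1.10, k = 3.62 × 10⁻⁶ M⁻¹ s⁻¹)
    2 L → Z (k = 1.70 × 10⁻⁴ M⁻¹ s⁻¹)

At the start of the flask, L went by the path to Z at 11.6 times its rate by J + L. At 6.00 d the flask holds Z at 0.187 M beside X at 0.101 M, with L at 0.00984% of its charge. Above Monday's last reading of J, the flask's reach is larger by 0.0257, where the reach slope gave 0.0283. For a further flask, like this one but with 0.19 M of L, below Monday's charge, the same slope gives J 86.2%, and that flask holds 86.6%.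

All runs were computed with made-up constants; the scatter is artificial.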